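**Retrosynthetic overview**
1. Target ⇐ reagent-controlled Sharpless epoxidation of the 13E allylic alcohol, after adjusting C-19 (CH2OH → CO2Me) on the bicyclic core.
2. Bicyclic core ⇐ one cation–olefin cascade of an acyclic C20 epoxy-triene. An exocyclic (S)-2,2-disubstituted oxirane starts it, ring A closes first (C4–C5), ring B second (C10–C9), and an allylsilane ends it as the 8(17)-alkene. The (Z)-C5=C10 alkene dictates the cis ring fusion.
3. Acyclic chain ⇐ two B-alkyl Suzuki couplings (C1–C10 and C7–C8) that fix both trisubstituted alkene geometries.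
4. Building blocks ⇐ methallyl alcohol (chiral oxirane), acrolein (Z-iododiene), geranyl acetate (side chain with Z-bromoallylsilane).

Assumption: the SMILES is read literally as (4S,5S,9S,10R,13R,14R). The decalin is therefore cis-fused (H-5, CH3-20, the C-9 side chain and the C-4 ester all on the same face), i.e. the 5-epimer of the usual labdane series. Labdane numbering is used for locants.

Step 1
Reactants: 1 2-methylprop-2-en-1-ol
Product: 3 [(2S)-2-methyloxiran-2-yl]methyl 4-methylbenzenesulfonate, via (R)-2-methylglycidol 2 (not isolated)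
Conditions: Ti(OiPr)4 (5 mol %), D-(−)-DIPT (6 mol %), TBHP (1.5 equiv), 4 Å MS, CH2Cl2, −20 °C; then P(OMe)3; then Et3N, DMAP (cat.), TsCl, −10 °C
Reagents that add atoms: tert-butyl hydroperoxide, CC(C)(C)OO; 4-toluenesulfonyl chloride, Cc1ccc(cc1)S(=O)(=O)Cl
Why: Katsuki–Sharpless asymmetric epoxidation with the D-(−)-tartrate catalyst sets the quaternary centre (later C-4) as (R)-2-methylglycidol, which is tosylated in situ (the CIP label becomes S, the geometry is unchanged).

Step 2
Reactants: 3 [(2S)-2-methyloxiran-2-yl]methyl 4-methylbenzenesulfonate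
Product: 5 (2S)-2-methyl-2-(prop-2-en-1-yl)oxirane, via hydroxy tosylate magnesium alkoxide 4 (not isolated)
Conditions: CH2=CHMgBr (1.3 equiv), CuI (10 mol %), THF, −40 → −20 °C; then rt, 3 h; product handled as a distilled THF solution (volatile)
Reagents that add atoms: vinylmagnesium bromide, C=C[Mg]Br
Why: Copper-catalysed Grignard opening occurs at the oxirane CH2 and the tertiary alkoxide then closes onto the CH2OTs carbon (3-exo-tet epoxide transposition), so no bond to the quaternary centre is broken and its configuration is carried over.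

Step 3
Reactants: 6 acrolein; 7 ethyltriphenylphosphonium iodide
Product: 11 (3Z)-4-iodopenta-1,3-diene, via ethylidenetriphenylphosphorane 8 (not isolated), via (1-iodoethyl)triphenylphosphonium iodide 9 (not isolated), via (1-iodoethylidene)triphenylphosphorane 10 (not isolated)
Conditions: 7, n-BuLi, THF, 0 °C; I2, −78 °C; NaHMDS, −78 → −20 °C; then 6, −78 °C → rt, dark
Reagents that add atoms: iodine, II
Why: Zhao's α-iodoethylidene variant of the Stork–Zhao Wittig olefination gives the (Z)-2-iodoalkene under kinetic control, with iodine cis to the vinyl group.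

Step 4
Reactants: 5 (2S)-2-methyl-2-(prop-2-en-1-yl)oxirane; 11 (3Z)-4-iodopenta-1,3-diene
Product: 13 (2S)-2-methyl-2-[(4Z)-4-methylhepta-4,6-dien-1-yl]oxirane, via B-alkyl-9-BBN adduct 12 (not isolated)
Conditions: 5, 9-BBN (1.1 equiv), THF, 0 °C → rt; then 11, Pd(dppf)Cl2 (5 mol %), AsPh3 (5 mol %), K3PO4 (3 M aq), DMF, rt
Reagents that add atoms: none
Why: 9-BBN hydroborates the monosubstituted alkene anti-Markovnikov without opening the oxirane, and the B-alkyl Suzuki–Miyaura coupling replaces iodine with retention, so C-1 is cis to C-6 on the C5=C10 alkene.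

Step 5
Reactants: 14 geranyl acetate
Product: 16 (2E)-3-methyl-6-oxohex-2-en-1-yl acetate, via 6,7-epoxygeranyl acetate 15 (not isolated)
Conditions: mCPBA (1.05 equiv), CH2Cl2, 0 °C; then H5IO6 (1.2 equiv), THF/Et2O, 0 °C
Reagents that add atoms: 3-chloroperbenzoic acid, OOC(=O)c1cccc(Cl)c1
Why: Prilezhaev epoxidation is selective for the electron-rich 6,7-alkene (the 2,3-alkene is deactivated by the allylic acetate), and periodic acid cleaves the epoxide via the diol to the aldehyde, leaving the 2E alkene untouched.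

Step 6
Reactants: 16 (2E)-3-methyl-6-oxohex-2-en-1-yl acetate
Product: 17 (2E)-7,7-dibromo-3-methylhepta-2,6-dien-1-yl acetate
Conditions: CBr4 (2 equiv), PPh3 (4 equiv), CH2Cl2, 0 °C
Reagents that add atoms: carbon tetrabromide, BrC(Br)(Br)Br
Why: Ramirez/Corey–Fuchs dibromo-olefination of the aldehyde, to which the acetate and the trisubstituted alkene are inert.

Step 7
Reactants: 17 (2E)-7,7-dibromo-3-methylhepta-2,6-dien-1-yl acetate
Product: 18 (2E,6Z)-7-bromo-3-methyl-8-(trimethylsilyl)octa-2,6-dien-1-yl acetate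
Conditions: Me3SiCH2MgCl + ZnCl2 (THF, 0 °C) → Me3SiCH2ZnCl (1.3 equiv); Pd(DPEphos)Cl2 (3 mol %), THF, 0 °C → rt
Reagents that add atoms: (trimethylsilyl)methylmagnesium chloride, C[Si](C)(C)C[Mg]Cl
Why: Negishi trans-selective monoalkylation of a 1,1-dibromoalkene, in which oxidative addition occurs at the less hindered C–Br bond trans to the chain, so CH2SiMe3 enters trans to C-11 and the remaining bromine is cis to it.

Step 8
Reactants: 13 (2S)-2-methyl-2-[(4Z)-4-methylhepta-4,6-dien-1-yl]oxirane; 18 (2E,6Z)-7-bromo-3-methyl-8-(trimethylsilyl)octa-2,6-dien-1-yl acetate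
Product: 20 (2E,6E,10Z)-3,11-dimethyl-14-[(2S)-2-methyloxiran-2-yl]-7-[(trimethylsilyl)methyl]tetradeca-2,6,10-trien-1-yl acetate, via homoallyl-9-BBN adduct 19 (not isolated)
Conditions: 13, 9-BBN (1.05 equiv), THF, 0 °C → rt; then 18, Pd(dppf)Cl2 (5 mol %), AsPh3 (10 mol %), K3PO4 (aq), DMF/THF, rt
Reagents that add atoms: none
Why: 9-BBN adds to the terminal CH2 of the 1,3-diene (as in the homogeraniol synthesis from the analogous triene), and B-alkyl Suzuki–Miyaura coupling with retention at the (Z)-bromide places C-7 cis to C-11, completing the trisubstituted allylsilane (the 6E label is only a CIP consequence of silicon).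

Step 9
Reactants: 20 (2E,6E,10Z)-3,11-dimethyl-14-[(2S)-2-methyloxiran-2-yl]-7-[(trimethylsilyl)methyl]tetradeca-2,6,10-trien-1-yl acetate
Product: 21 (13E)-19-hydroxy-5β-labda-8(17),13-dien-15-yl acetate
Conditions: MeAlCl2 (2.5 equiv), CH2Cl2, −78 °C, 30 min; Et3N/MeOH, then aq. Rochelle salt
Reagents that add atoms: none
Why: Proposed new method: Lewis-acid activation of the exocyclic 2,2-disubstituted oxirane should trigger a concerted cation–olefin bicyclisation (closest known type: the MeAlCl2 epoxy-polyene cyclisation with allylsilane termination), in which the C5=C10 π-bond opens the oxirane at the tertiary carbon with inversion (C-4 = S, oxygen stays on C-19), the tied-back oxirane CH2 takes the axial site syn to C-20 in the chair transition state, anti addition across the (Z)-C5=C10 alkene enforces the cis fusion (5β-H), chair closure of ring B with C-11 cis to C-7 puts the side chain axial (β) at C-9, and loss of Me3Si+ fixes the 8(17)-alkene while the acetate-deactivated 13-alkene stays out.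

Step 10
Reactants: 21 (13E)-19-hydroxy-5β-labda-8(17),13-dien-15-yl acetate
Product: 23 (13E)-15-acetoxy-5β-labda-8(17),13-dien-19-oic acid, via C-19 aldehyde 22 (not isolated)
Conditions: Jones reagent (CrO3, H2SO4, H2O), acetone, 0 °C, 30 min; i-PrOH quench
Reagents that add atoms: water (from the Jones reagent), O
Why: Jones oxidation takes the neopentyl primary alcohol through the aldehyde hydrate to the acid; C-4 is quaternary so nothing can epimerise, and the isolated alkenes and the acetate tolerate brief exposure at 0 °C.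

Step 11
Reactants: 23 (13E)-15-acetoxy-5β-labda-8(17),13-dien-19-oic acid
Product: 25 methyl (13E)-15-hydroxy-5β-labda-8(17),13-dien-19-oate, via methyl ester acetate 24 (not isolated)
Conditions: TMSCHN2, PhMe/MeOH (4:1), 0 °C → rt; AcOH; then K2CO3, MeOH, rt
Reagents that add atoms: (trimethylsilyl)diazomethane, C[Si](C)(C)C=[N+]=[N-]
Why: O-methylation of the hindered acid with TMSCHN2/MeOH needs no attack at the carbonyl, and the following K2CO3 methanolysis removes only the primary allylic acetate because the axial neopentyl C-19 ester is inert to transesterification.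

Step 12
Reactants: 25 methyl (13E)-15-hydroxy-5β-labda-8(17),13-dien-19-oate
Product: 26 methyl (13R,14R)-13,14-epoxy-15-hydroxy-5β-labd-8(17)-en-19-oate
Conditions: Ti(OiPr)4 (10 mol %), D-(−)-DIPT (12 mol %), TBHP (2 equiv, decane), 4 Å MS, CH2Cl2, −20 °C
Reagents that add atoms: tert-butyl hydroperoxide, CC(C)(C)OO
Why: Katsuki–Sharpless epoxidation is reagent-controlled and touches only the alkene bearing the allylic hydroxyl (the 8(17)-alkene has none), and the D-(−)-tartrate delivers oxygen to the face of the 13E alkene that gives the (13R,14R)-trans-epoxide.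

**Compound list**
1 | 2-methylprop-2-en-1-ol (methallyl alcohol) | C=C(C)CO | starting material
2 | [(2R)-2-methyloxiran-2-yl]methanol ((R)-2-methylglycidol) | OC[C@]1(C)CO1 | intermediate
3 | [(2S)-2-methyloxiran-2-yl]methyl 4-methylbenzenesulfonate | Cc1ccc(cc1)S(=O)(=O)OC[C@]1(C)CO1 | intermediate
4 | (2S)-2-hydroxy-2-methylpent-4-en-1-yl 4-methylbenzenesulfonate (present as its bromomagnesium alkoxide) | C=CC[C@](C)(O)COS(=O)(=O)c1ccc(C)cc1 | intermediate
5 | (2S)-2-methyl-2-(prop-2-en-1-yl)oxirane | C=CC[C@@]1(C)CO1 | intermediate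
6 | acrolein (prop-2-enal) | C=CC=O | starting material
7 | ethyltriphenylphosphonium iodide | CC[P+](c1ccccc1)(c1ccccc1)c1ccccc1.[I-] | starting material
8 | ethylidenetriphenylphosphorane | CC=P(c1ccccc1)(c1ccccc1)c1ccccc1 | intermediate
9 | (1-iodoethyl)triphenylphosphonium iodide | CC(I)[P+](c1ccccc1)(c1ccccc1)c1ccccc1.[I-] | intermediate
10 | (1-iodoethylidene)triphenylphosphorane | CC(I)=P(c1ccccc1)(c1ccccc1)c1ccccc1 | intermediate
11 | (3Z)-4-iodopenta-1,3-diene | C=C/C=C(/C)I | intermediate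
12 | 9-{3-[(2S)-2-methyloxiran-2-yl]propyl}-9-borabicyclo[3.3.1]nonane | C1CC2CCCC(C1)B2CCC[C@@]1(C)CO1 | intermediate
13 | (2S)-2-methyl-2-[(4Z)-4-methylhepta-4,6-dien-1-yl]oxirane | C=C/C=C(/C)CCC[C@@]1(C)CO1 | intermediate
14 | geranyl acetate, (2E)-3,7-dimethylocta-2,6-dien-1-yl acetate | CC(=O)OC/C=C(\C)CCC=C(C)C | starting material
15 | (2E)-5-(3,3-dimethyloxiran-2-yl)-3-methylpent-2-en-1-yl acetate (6,7-epoxygeranyl acetate, racemic) | CC(=O)OC/C=C(\C)CCC1OC1(C)C | intermediate
16 | (2E)-3-methyl-6-oxohex-2-en-1-yl acetate | CC(=O)OC/C=C(\C)CCC=O | intermediate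
17 | (2E)-7,7-dibromo-3-methylhepta-2,6-dien-1-yl acetate | CC(=O)OC/C=C(\C)CCC=C(Br)Br | intermediate
18 | (2E,6Z)-7-bromo-3-methyl-8-(trimethylsilyl)octa-2,6-dien-1-yl acetate | CC(=O)OC/C=C(\C)CC/C=C(\Br)C[Si](C)(C)C | intermediate
19 | 9-{(3Z)-4-methyl-7-[(2S)-2-methyloxiran-2-yl]hept-3-en-1-yl}-9-borabicyclo[3.3.1]nonane | C1CC2CCCC(C1)B2CC/C=C(/C)CCC[C@@]1(C)CO1 | intermediate
20 | (2E,6E,10Z)-3,11-dimethyl-14-[(2S)-2-methyloxiran-2-yl]-7-[(trimethylsilyl)methyl]tetradeca-2,6,10-trien-1-yl acetate | CC(=O)OC/C=C(\C)CC/C=C(/C[Si](C)(C)C)CC/C=C(/C)CCC[C@@]1(C)CO1 | intermediate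
21 | (13E)-19-hydroxy-5β-labda-8(17),13-dien-15-yl acetate (4S,5S,9S,10R; cis-fused decalin) | C=C1CC[C@H]2[C@](C)(CCC[C@]2(C)CO)[C@H]1CC/C(C)=C/COC(C)=O | intermediate
22 | (13E)-19-oxo-5β-labda-8(17),13-dien-15-yl acetate (4S,5S,9S,10R) | C=C1CC[C@H]2[C@](C)(CCC[C@]2(C)C=O)[C@H]1CC/C(C)=C/COC(C)=O | intermediate
23 | (13E)-15-acetoxy-5β-labda-8(17),13-dien-19-oic acid (4S,5S,9S,10R) | C=C1CC[C@H]2[C@](C)(CCC[C@]2(C)C(O)=O)[C@H]1CC/C(C)=C/COC(C)=O | intermediate
24 | methyl (13E)-15-acetoxy-5β-labda-8(17),13-dien-19-oate (4S,5S,9S,10R) | C=C1CC[C@H]2[C@](C)(CCC[C@]2(C)C(=O)OC)[C@H]1CC/C(C)=C/COC(C)=O | intermediate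
25 | methyl (13E)-15-hydroxy-5β-labda-8(17),13-dien-19-oate (4S,5S,9S,10R) | C=C1CC[C@H]2[C@](C)(CCC[C@]2(C)C(=O)OC)[C@H]1CC/C(C)=C/CO | intermediate
26 | methyl (13R,14R)-13,14-epoxy-15-hydroxy-5β-labd-8(17)-en-19-oate (4S,5S,9S,10R,13R,14R; CNP0175926.1) | C=C1CC[C@H]2[C@](C)(CCC[C@]2(C)C(=O)OC)[C@H]1CC[C@@]1(C)O[C@@H]1CO | target

**Step count**
Total steps: 12. Longest linear sequence: 8 steps (1 → 2 → 4 → 8 → 9 → 10 → 11 → 12 from methallyl alcohol; equally 5 → 6 → 7 → 8 → 9 → 10 → 11 → 12 from geranyl acetate).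

**Three steps most likely to fail**

Step 9 (bicyclisation). The risks are:
- the chair with CH3 rather than the oxirane CH2 axial, which would give the C-4/ring mismatched diastereomer;
- leakage from the concerted anti pathway, giving trans-fused or 9-epi isomers;
- Meinwald rearrangement of the oxirane to an aldehyde.

The fallback moves the oxirane into the ring-forming chain so that alkene geometry, not a conformational preference, fixes C-4. It sets out from 6, 11 and 18 and comes back at 21. Still–Gennari olefination of 6 (methyl 2-[bis(2,2,2-trifluoroethoxy)phosphoryl]propanoate, KHMDS, 18-crown-6, THF, −78 °C) gives methyl (2Z)-2-methylpenta-2,4-dienoate F1, and DIBAL-H reduction gives (2Z)-2-methylpenta-2,4-dien-1-ol F2. 9-BBN (2.1 equiv) converts this into the O,C-bis(9-BBN) adduct F3, which is coupled with 11 (Pd(dppf)Cl2, K3PO4) to give (2Z,6Z)-2,6-dimethylnona-2,6,8-trien-1-ol F4. A second hydroboration gives the O,C-bis(9-BBN) adduct F5, and coupling with 18 gives the tetraenol acetate F6. Sharpless epoxidation of the free (Z)-allylic alcohol with D-(−)-DIPT gives the 2,3-epoxy alcohol F7. MeAlCl2 at −78 °C then cyclises it, with the CH2OH group necessarily axial because it is cis to C-2 on the oxirane, to the 3β,19-diol F8. 1,1'-Thiocarbonyldiimidazole gives the cyclic thionocarbonate F9, and Bu3SnH/AIBN in refluxing toluene (Barton-type fragmentation to the secondary C-3 radical, loss of COS, KF work-up) returns 21.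

Step 8 (second fragment coupling). The risks are incomplete or unselective hydroboration of diene 13, slow coupling at the hindered bromoallylsilane, and Pd π-allyl chemistry at the allylic acetate. The fallback grows the chain iteratively instead of joining two large fragments. It sets out from 18 and from 5 (as its borane 12) and comes back at 20, without needing 11 or 13. Hydroboration of commercial acrolein diethyl acetal gives 9-(3,3-diethoxypropyl)-9-BBN F10, which couples with 18 to give the diethyl acetal F11. PPTS in wet acetone releases the aldehyde F12. Zhao olefination with ylide 10 (generated as in step 3) gives the (Z)-iodide F13, and B-alkyl Suzuki coupling of F13 with 12 gives 20.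

Step 3 (iododiene). The risks are polymerisation of acrolein under the basic ylide conditions and loss of the volatile, light-sensitive product. The fallback builds the diene after the coupling instead of before it. It sets out from 5 (as its borane 12) and comes back at 13. Commercial but-2-yn-1-ol is converted (Red-Al, then I2) into (2Z)-3-iodobut-2-en-1-ol F14. Suzuki coupling with 12 gives the allylic alcohol F15, MnO2 oxidation gives the (2Z)-enal F16 (used at once to avoid Z/E isomerisation), and Wittig methylenation (Ph3P=CH2, THF, −78 → 0 °C) gives 13.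

**Further compounds**
F1 | step 9 | methyl (2Z)-2-methylpenta-2,4-dienoate | C=C/C=C(/C)C(=O)OC
F2 | step 9 | (2Z)-2-methylpenta-2,4-dien-1-ol | C=C/C=C(/C)CO
F3 | step 9 | 9-{[(2Z)-5-(9-borabicyclo[3.3.1]nonan-9-yl)-2-methylpent-2-en-1-yl]oxy}-9-borabicyclo[3.3.1]nonane | C1CC2CCCC(C1)B2OC/C(C)=C\CCB1C2CCCC1CCC2
F4 | step 9 | (2Z,6Z)-2,6-dimethylnona-2,6,8-trien-1-ol | C=C/C=C(/C)CC/C=C(/C)CO
F5 | step 9 | 9-{[(2Z,6Z)-9-(9-borabicyclo[3.3.1]nonan-9-yl)-2,6-dimethylnona-2,6-dien-1-yl]oxy}-9-borabicyclo[3.3.1]nonane | C1CC2CCCC(C1)B2OC/C(C)=C\CC/C(C)=C\CCB1C2CCCC1CCC2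
F6 | step 9 | (2E,6E,10Z,14Z)-16-hydroxy-3,11,15-trimethyl-7-[(trimethylsilyl)methyl]hexadeca-2,6,10,14-tetraen-1-yl acetate | CC(=O)OC/C=C(\C)CC/C=C(/C[Si](C)(C)C)CC/C=C(/C)CC/C=C(/C)CO
F7 | step 9 | (2E,6E,10Z)-13-[(2S,3R)-3-(hydroxymethyl)-3-methyloxiran-2-yl]-3,11-dimethyl-7-[(trimethylsilyl)methyl]trideca-2,6,10-trien-1-yl acetate | CC(=O)OC/C=C(\C)CC/C=C(/C[Si](C)(C)C)CC/C=C(/C)CC[C@@H]1O[C@]1(C)CO
F8 | step 9 | (13E)-3β,19-dihydroxy-5β-labda-8(17),13-dien-15-yl acetate | C=C1CC[C@H]2[C@](C)(CC[C@H](O)[C@]2(C)CO)[C@H]1CC/C(C)=C/COC(C)=O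
F9 | step 9 | (13E)-3β,19-(thiocarbonyldioxy)-5β-labda-8(17),13-dien-15-yl acetate (cyclic thionocarbonate) | C=C1CC[C@H]2[C@](C)(CC[C@@H]3OC(=S)OC[C@]23C)[C@H]1CC/C(C)=C/COC(C)=O
F10 | step 8 | 9-(3,3-diethoxypropyl)-9-borabicyclo[3.3.1]nonane | CCOC(CCB1C2CCCC1CCC2)OCC
F11 | step 8 | (2E,6E)-10,10-diethoxy-3-methyl-7-[(trimethylsilyl)methyl]deca-2,6-dien-1-yl acetate | CC(=O)OC/C=C(\C)CC/C=C(/C[Si](C)(C)C)CCC(OCC)OCC
F12 | step 8 | (2E,6E)-3-methyl-10-oxo-7-[(trimethylsilyl)methyl]deca-2,6-dien-1-yl acetate | CC(=O)OC/C=C(\C)CC/C=C(/C[Si](C)(C)C)CCC=O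
F13 | step 8 | (2E,6E,10Z)-11-iodo-3-methyl-7-[(trimethylsilyl)methyl]dodeca-2,6,10-trien-1-yl acetate | CC(=O)OC/C=C(\C)CC/C=C(/C[Si](C)(C)C)CC/C=C(\I)C
F14 | step 3 | (2Z)-3-iodobut-2-en-1-ol | C/C(I)=C/CO
F15 | step 3 | (2Z)-3-methyl-6-[(2S)-2-methyloxiran-2-yl]hex-2-en-1-ol | OC/C=C(/C)CCC[C@@]1(C)CO1
F16 | step 3 | (2Z)-3-methyl-6-[(2S)-2-methyloxiran-2-yl]hex-2-enal | O=C/C=C(/C)CCC[C@@]1(C)CO1
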